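**Plan**

- Ring numbering used here: C1 (CH–OAc), C2 (C–OMe), C3 (=CH), C4 (CH–OH), C5 (=CH), C6 (carries the side chain). The retrosynthesis cuts C2–C3 and C4–C5 together: C3–C4 is vinylene carbonate and C5–C6–C1–C2 is the achiral 1-methoxy-3-alkylbuta-1,3-diene 3. Further cuts: the C1 acetate (delivered through palladium), the carbinol–tridecyl bond of the side chain (aldehyde plus dialkylzinc) and the diene (alkyne 1 plus methyl vinyl ether).
- Forward: diene (step 1), Diels–Alder closure of the only ring (2), alkene shift into the enol ether (3), palladium-mediated 1,4-transposition of one carbonate oxygen to C1 as acetate, run as a kinetic resolution (4), completion of the side chain on the resolved ring (5–9), then a ketone/selenide detour that makes C5=C6 last and without acid (10–12).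
- Enabling feature: the free C4–OH and the C1–OAc are cis-1,4 across the C2=C3 enol ether, so the ring edge C3–C4 is what remains of a cis-1,2-diol after an allylic transposition. The cyclic carbonate (a ring not in the target) holds the two oxygens cis, keeps one as C4–OH and gives up the other as leaving group.
- Stereochemistry: the diene carries no stereocentre, so the cycloaddition gives one racemic compound. The ring's absolute configuration is chosen by the chiral palladium catalyst in step 4. The side-chain (R) centre is made only afterwards, under catalyst control, in step 8. The cis C1/C4 relation comes from the carbonate and net retention at palladium. C4 is re-set by Luche reduction under control of the temporary C5 (selenide) and C6 centres, which vanish in step 12.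

Key step: step 2

Assumption: racemic 5 and 6 are drawn and named as the enantiomer that is carried on.
Assumption: step 4 is written for the ligand enantiomer whose palladium complex ionises (3aR,6S,7aR)-6 faster.
Assumption: (1S,2S)-1,2-bis(trifluoromethanesulfonamido)cyclohexane is taken as the ligand enantiomer that gives the (R) carbinol in step 8; if the sense is the reverse, the (1R,2R)-ligand is used.

Step 1
Reactants: 1 tert-butyl(but-3-yn-1-yloxy)dimethylsilane; 2 methyl vinyl ether
Product: 3 tert-butyl{[(4E)-5-methoxy-3-methylidenepent-4-en-1-yl]oxy}dimethylsilane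
Conditions: second-generation Grubbs catalyst (5 mol %), 2 (excess), benzene, sealed tube, 50 °C
Reagents that add atoms: methyl vinyl ether (2), COC=C
Why: Intermolecular enol ether–alkyne (cross enyne) metathesis of a terminal alkyne should give the 2-substituted 1-alkoxy-1,3-diene in one step, with the (E)-enol ether expected as the main isomer and the only one able to react in step 2.

Step 2
Reactants: 3 tert-butyl{[(4E)-5-methoxy-3-methylidenepent-4-en-1-yl]oxy}dimethylsilane; 4 vinylene carbonate
Product: 5 rac-(3aR,4S,7aR)-6-{2-[(tert-butyldimethylsilyl)oxy]ethyl}-4-methoxy-3a,4,7,7a-tetrahydro-1,3-benzodioxol-2-one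
Conditions: 4 (3 equiv), toluene, BHT (cat.), sealed tube, 150 °C
Reagents that add atoms: vinylene carbonate (4), O=C1OC=CO1
Why: Concerted suprafacial thermal [4+2] cycloaddition between the electron-rich (E)-1-methoxy diene and vinylene carbonate; the closest known reaction type is the Diels–Alder reaction of 1-oxygenated butadienes with vinylene carbonate used for conduritols. The cyclohexene ring is closed intermolecularly by forming at once the bond from the diene CH2 terminus to one carbonate carbon and the bond from the methoxy-bearing terminus to the other. The cis ring fusion (C3a, C7a) follows from the cis geometry locked in the cyclic dienophile, and the methoxy-bearing C4 is set cis to the carbonate by the endo rule, which places the C4 hydrogen on the face opposite the carbonate for step 3. The dienophile is symmetrical, so there is no regiochemical issue, and the substitution of the diene alone decides which ring carbon carries the methoxy group and which the side-chain arm. Diene 3 has no stereocentre, so the adduct should form as a single racemic diastereomer, and its absolute configuration is chosen in step 4.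

Step 3
Reactants: 5 rac-(3aR,4S,7aR)-6-{2-[(tert-butyldimethylsilyl)oxy]ethyl}-4-methoxy-3a,4,7,7a-tetrahydro-1,3-benzodioxol-2-one
Product: 6 rac-(3aR,6S,7aR)-6-{2-[(tert-butyldimethylsilyl)oxy]ethyl}-4-methoxy-3a,6,7,7a-tetrahydro-1,3-benzodioxol-2-one
Conditions: RuHCl(CO)(PPh3)3 (5 mol %), toluene, 80 °C
Reagents that add atoms: none
Why: Ruthenium hydride isomerisation of an allyl ether to the enol ether: Ru–H should add to the ring alkene from the face opposite the carbonate with the metal on the less substituted carbon, and β-hydride elimination of the C4 hydrogen on that same face gives the conjugated enol ether with the new C6 hydrogen trans to the carbonate (relative configuration only, the material stays racemic).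

Step 4
Reactants: 6 rac-(3aR,6S,7aR)-6-{2-[(tert-butyldimethylsilyl)oxy]ethyl}-4-methoxy-3a,6,7,7a-tetrahydro-1,3-benzodioxol-2-one
Product: 7 (1S,4R,6S)-6-{2-[(tert-butyldimethylsilyl)oxy]ethyl}-4-hydroxy-2-methoxycyclohex-2-en-1-yl acetate
Conditions: Pd2(dba)3·CHCl3 (2.5 mol %), DACH-phenyl Trost ligand [N,N′-trans-cyclohexane-1,2-diylbis(2-diphenylphosphinobenzamide)] (7.5 mol %, of the enantiomeric series that gives 7), AcOH (0.5 equiv), THF, 0 °C; unreacted (3aS,6R,7aS)-6 removed by chromatography
Reagents that add atoms: acetic acid, CC(O)=O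
Why: Decarboxylative Tsuji–Trost 1,4-substitution of a cyclic vinyl carbonate (the carbonate counterpart of the vinyl epoxide to cis-4-acetoxy-2-enol reaction) run as a kinetic resolution: ionisation by zerovalent palladium with inversion, loss of CO2 and attack of acetate anti to palladium at the allyl terminus remote from the alkoxide give net retention, so the acetate ends up cis to the hydroxyl, while the chiral ligand should ionise only the matched (3aR,6S,7aR) enantiomer and the half equivalent of acetic acid stops the reaction at half conversion.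

Step 5
Reactants: 7 (1S,4R,6S)-6-{2-[(tert-butyldimethylsilyl)oxy]ethyl}-4-hydroxy-2-methoxycyclohex-2-en-1-yl acetate
Product: 8 (1S,4R,6S)-4-hydroxy-6-(2-hydroxyethyl)-2-methoxycyclohex-2-en-1-yl acetate
Conditions: Bu4NF (1.2 equiv), AcOH (1.2 equiv), THF, 0 °C to rt
Reagents that add atoms: none
Why: Fluoride cleavage of the primary silyl ether, buffered with acetic acid so that the acetate should not migrate and the acid-sensitive 3-methoxy allylic alcohol should not ionise.

Step 6
Reactants: 8 (1S,4R,6S)-4-hydroxy-6-(2-hydroxyethyl)-2-methoxycyclohex-2-en-1-yl acetate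
Product: 9 (1S,6S)-2-methoxy-4-oxo-6-(2-oxoethyl)cyclohex-2-en-1-yl acetate
Conditions: Dess–Martin periodinane (2.5 equiv), NaHCO3, CH2Cl2, 0 °C to rt
Reagents that add atoms: none
Why: Dess–Martin oxidation of both hydroxyl groups at once: the primary alcohol gives the aldehyde and the 3-methoxy allylic alcohol gives the robust vinylogous ester, which also makes the neighbouring ring CH2 acidic for step 10.

Step 7
Reactants: 10 1-tridecene; 11 diethylzinc
Product: 13 ditridecylzinc, via diethyl(tridecyl)borane 12 (not isolated)
Conditions: Et2BH (from BH3·SMe2 and Et3B), neat, 0 °C to rt; then 11 (2 equiv), 0 °C; volatiles removed in vacuo, residue taken up in toluene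
Reagents that add atoms: diethylzinc (11), CC[Zn]CC
Why: Anti-Markovnikov hydroboration of the terminal alkene followed by boron–zinc exchange should give the salt-free dialkylzinc once triethylborane and excess diethylzinc are pumped off.

Step 8
Reactants: 9 (1S,6S)-2-methoxy-4-oxo-6-(2-oxoethyl)cyclohex-2-en-1-yl acetate; 13 ditridecylzinc
Product: 14 (1S,6S)-6-[(2R)-2-hydroxypentadecyl]-2-methoxy-4-oxocyclohex-2-en-1-yl acetate
Conditions: 13 (2 equiv), Ti(OiPr)4 (2 equiv), (1S,2S)-1,2-bis(trifluoromethanesulfonamido)cyclohexane (8 mol %), toluene, −20 °C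
Reagents that add atoms: ditridecylzinc (13), CCCCCCCCCCCCC[Zn]CCCCCCCCCCCCC
Why: Titanium-mediated, bis-sulfonamide-catalysed enantioselective addition of a dialkylzinc to an aliphatic aldehyde: the chiral titanium complex chooses the aldehyde face (reagent control, the ring centres being too remote to compete) and so sets the (R) carbinol, while the vinylogous ester carbonyl and the acetate should not react with the dialkylzinc.

Step 9
Reactants: 14 (1S,6S)-6-[(2R)-2-hydroxypentadecyl]-2-methoxy-4-oxocyclohex-2-en-1-yl acetate
Product: 15 (1S,6S)-6-[(2R)-2-acetoxypentadecyl]-2-methoxy-4-oxocyclohex-2-en-1-yl acetate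
Conditions: Ac2O, pyridine, DMAP (cat.), CH2Cl2, rt
Reagents that add atoms: acetic anhydride, CC(=O)OC(C)=O
Why: DMAP-catalysed acetylation installs the side-chain acetate of the target without touching the carbinol configuration.

Step 10
Reactants: 15 (1S,6S)-6-[(2R)-2-acetoxypentadecyl]-2-methoxy-4-oxocyclohex-2-en-1-yl acetate
Product: 17 (1S,5S,6R)-6-[(2R)-2-acetoxypentadecyl]-2-methoxy-4-oxo-5-(phenylselanyl)cyclohex-2-en-1-yl acetate, via lithium cross-conjugated dienolate 16 (not isolated)
Conditions: LiN(iPr)2 (1.05 equiv), THF, −78 °C; then PhSeCl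
Reagents that add atoms: benzeneselenenyl chloride, Cl[Se]c1ccccc1
Why: Kinetic deprotonation of a 3-alkoxy enone takes place at the α′ carbon (C5) rather than at the acetates, and selenenylation of the enolate should occur trans to the neighbouring side chain, which places selenium cis to the C6 hydrogen needed in step 12.

Step 11
Reactants: 17 (1S,5S,6R)-6-[(2R)-2-acetoxypentadecyl]-2-methoxy-4-oxo-5-(phenylselanyl)cyclohex-2-en-1-yl acetate
Product: 18 (1S,4S,5S,6R)-6-[(2R)-2-acetoxypentadecyl]-4-hydroxy-2-methoxy-5-(phenylselanyl)cyclohex-2-en-1-yl acetate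
Conditions: NaBH4, CeCl3·7H2O, MeOH, −78 °C
Reagents that add atoms: none
Why: Luche 1,2-reduction, in which axial hydride attack should give the equatorial alcohol trans to the equatorial phenylselanyl group and therefore cis to the C1 acetate.

Step 12
Reactants: 18 (1S,4S,5S,6R)-6-[(2R)-2-acetoxypentadecyl]-4-hydroxy-2-methoxy-5-(phenylselanyl)cyclohex-2-en-1-yl acetate
Product: 20 (1S,4R)-6-[(2R)-2-acetoxypentadecyl]-4-hydroxy-2-methoxycyclohexa-2,5-dien-1-yl acetate, via β-hydroxy selenoxide 19 (not isolated)
Conditions: H2O2 (30 % aq), pyridine, CH2Cl2, 0 °C to rt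
Reagents that add atoms: none
Why: Selenide oxidation and selenoxide syn-elimination; β-hydroxy selenoxides eliminate away from the carbinol carbon, so the C6 hydrogen cis to selenium is removed and the C5=C6 bond forms under neutral conditions that the acid-sensitive dienol should survive.

**Compound list**

1 | tert-butyl(but-3-yn-1-yloxy)dimethylsilane | C#CCCO[Si](C)(C)C(C)(C)C | starting material
2 | methyl vinyl ether | COC=C | starting material
3 | tert-butyl{[(4E)-5-methoxy-3-methylidenepent-4-en-1-yl]oxy}dimethylsilane | C=C(CCO[Si](C)(C)C(C)(C)C)/C=C/OC | intermediate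
4 | vinylene carbonate | O=C1OC=CO1 | starting material
5 | rac-(3aR,4S,7aR)-6-{2-[(tert-butyldimethylsilyl)oxy]ethyl}-4-methoxy-3a,4,7,7a-tetrahydro-1,3-benzodioxol-2-one | CC(C)(C)[Si](C)(C)OCCC1=C[C@H](OC)[C@@H]2OC(=O)O[C@@H]2C1 | intermediate
6 | rac-(3aR,6S,7aR)-6-{2-[(tert-butyldimethylsilyl)oxy]ethyl}-4-methoxy-3a,6,7,7a-tetrahydro-1,3-benzodioxol-2-one | CC(C)(C)[Si](C)(C)OCC[C@@H]1C=C(OC)[C@@H]2OC(=O)O[C@@H]2C1 | intermediate
7 | (1S,4R,6S)-6-{2-[(tert-butyldimethylsilyl)oxy]ethyl}-4-hydroxy-2-methoxycyclohex-2-en-1-yl acetate | CC(C)(C)[Si](C)(C)OCC[C@H]1C[C@@H](O)C=C(OC)[C@H]1OC(C)=O | intermediate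
8 | (1S,4R,6S)-4-hydroxy-6-(2-hydroxyethyl)-2-methoxycyclohex-2-en-1-yl acetate | OCC[C@H]1C[C@@H](O)C=C(OC)[C@H]1OC(C)=O | intermediate
9 | (1S,6S)-2-methoxy-4-oxo-6-(2-oxoethyl)cyclohex-2-en-1-yl acetate | O=CC[C@H]1CC(=O)C=C(OC)[C@H]1OC(C)=O | intermediate
10 | 1-tridecene | C=CCCCCCCCCCCC | starting material
11 | diethylzinc | CC[Zn]CC | starting material
12 | diethyl(tridecyl)borane | CCCCCCCCCCCCCB(CC)CC | intermediate
13 | ditridecylzinc | CCCCCCCCCCCCC[Zn]CCCCCCCCCCCCC | intermediate
14 | (1S,6S)-6-[(2R)-2-hydroxypentadecyl]-2-methoxy-4-oxocyclohex-2-en-1-yl acetate | CCCCCCCCCCCCC[C@H](C[C@H]1CC(=O)C=C(OC)[C@H]1OC(C)=O)O | intermediate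
15 | (1S,6S)-6-[(2R)-2-acetoxypentadecyl]-2-methoxy-4-oxocyclohex-2-en-1-yl acetate | CCCCCCCCCCCCC[C@H](C[C@H]1CC(=O)C=C(OC)[C@H]1OC(C)=O)OC(C)=O | intermediate
16 | lithium cross-conjugated dienolate of 15 | CCCCCCCCCCCCC[C@H](C[C@H]1C=C([O-])C=C(OC)[C@H]1OC(C)=O)OC(C)=O.[Li+] | intermediate
17 | (1S,5S,6R)-6-[(2R)-2-acetoxypentadecyl]-2-methoxy-4-oxo-5-(phenylselanyl)cyclohex-2-en-1-yl acetate | CCCCCCCCCCCCC[C@H](C[C@H]1[C@H]([Se]c2ccccc2)C(=O)C=C(OC)[C@H]1OC(C)=O)OC(C)=O | intermediate
18 | (1S,4S,5S,6R)-6-[(2R)-2-acetoxypentadecyl]-4-hydroxy-2-methoxy-5-(phenylselanyl)cyclohex-2-en-1-yl acetate | CCCCCCCCCCCCC[C@H](C[C@H]1[C@H]([Se]c2ccccc2)[C@@H](O)C=C(OC)[C@H]1OC(C)=O)OC(C)=O | intermediate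
19 | selenoxide of 18 (configuration at selenium not defined) | CCCCCCCCCCCCC[C@H](C[C@H]1[C@H]([Se](=O)c2ccccc2)[C@@H](O)C=C(OC)[C@H]1OC(C)=O)OC(C)=O | intermediate
20 | (1S,4R)-6-[(2R)-2-acetoxypentadecyl]-4-hydroxy-2-methoxycyclohexa-2,5-dien-1-yl acetate | CCCCCCCCCCCCC[C@H](CC1=C[C@@H](O)C=C(OC)[C@H]1OC(C)=O)OC(C)=O | target

**Totals and risks**

Total step count: 12. Longest linear sequence: 11 steps (steps 1–6 and 8–12, from 1); step 7 is a one-step branch.

Steps most likely to fail:

1. Step 3. The ruthenium hydride may not add to the hindered trisubstituted ring alkene, or may move the double bond toward the ring CH2 or the side-chain arm instead of into conjugation with the methoxy group. Fallback, setting out from 5 and coming back at 8: hydroboration with 9-BBN (boron on the less substituted alkene carbon, anti to the carbonate), then oxidation of the organoborane with [C5H5NH][CrO3Cl], should give the racemic ring ketone F1 (carbonyl at the carbon that becomes C1). Triethylamine then expels the carbonate oxygen β to the ketone (E1cB, with loss of CO2) to give the racemic 4-hydroxy-2-methoxy enone F2. Acylative kinetic resolution with isobutyric anhydride and (S)-benzotetramisole (taken as the enantiomer that acylates the (4S)-carbinol) converts the unwanted enantiomer into the isobutyrate F3, which is removed; this replaces the selection of step 4. Unchanged (4R,6S)-F2 is silylated (TBSCl, imidazole) to the bis-silyl ether F4 and reduced with LiBH(s-Bu)3 from the face opposite the side-chain arm to the allylic alcohol F5. Acetylation (Ac2O, pyridine) gives the acetate F6, and removal of both silyl groups (Bu4NF, AcOH) gives 8.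

2. Step 4. The chiral palladium catalyst may not distinguish the two enantiomers of 6 well enough for a clean kinetic resolution. Fallback, setting out from 6 and coming back at 7: Pd(PPh3)4 and acetic acid (1.1 equiv) in THF convert both enantiomers, giving 7 together with its (1R,4S,6R)-enantiomer F7. Acylative kinetic resolution with (S)-benzotetramisole and isobutyric anhydride (enantiomer of the catalyst chosen so that the (4S)-carbinol reacts) then turns F7 into the isobutyrate F8, and unchanged 7 is separated from the ester by chromatography and enters step 5.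

3. Step 8. Alkyl transfer from the long-chain dialkylzinc may be slow, or the facial selectivity at the unbranched aldehyde may be low. Fallback, setting out from 9 and coming back at 14: allylboration at −78 °C with the enantiomer of B-allyldiisopinocampheylborane that gives the (R)-carbinol (expected to be the reagent made from (−)-α-pinene), followed by work-up with NaBO3·4H2O, gives the homoallylic alcohol F9. Cross-metathesis with 1-dodecene (second-generation Grubbs catalyst, CH2Cl2, 40 °C) gives the chain-extended alkene F10. Diimide (2-nitrobenzenesulfonylhydrazide, Et3N, CH2Cl2, rt) then saturates only the isolated disubstituted alkene and leaves the vinylogous ester untouched, giving 14.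

Further compounds

F1 | step 3 | rac-(3aR,4R,6S,7aR)-6-{2-[(tert-butyldimethylsilyl)oxy]ethyl}-4-methoxyhexahydro-1,3-benzodioxole-2,5-dione | CC(C)(C)[Si](C)(C)OCC[C@@H]1C(=O)[C@H](OC)[C@@H]2OC(=O)O[C@@H]2C1
F2 | step 3 | rac-(4R,6S)-6-{2-[(tert-butyldimethylsilyl)oxy]ethyl}-4-hydroxy-2-methoxycyclohex-2-en-1-one | CC(C)(C)[Si](C)(C)OCC[C@@H]1C(=O)C(OC)=C[C@H](O)C1
F3 | step 3 | isobutyrate of the (4S,6R)-enantiomer of F2 | CC(C)(C)[Si](C)(C)OCC[C@H]1C(=O)C(OC)=C[C@@H](OC(=O)C(C)C)C1
F4 | step 3 | (4R,6S)-4-[(tert-butyldimethylsilyl)oxy]-6-{2-[(tert-butyldimethylsilyl)oxy]ethyl}-2-methoxycyclohex-2-en-1-one | CC(C)(C)[Si](C)(C)OCC[C@@H]1C(=O)C(OC)=C[C@H](O[Si](C)(C)C(C)(C)C)C1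
F5 | step 3 | (1S,4R,6S)-4-[(tert-butyldimethylsilyl)oxy]-6-{2-[(tert-butyldimethylsilyl)oxy]ethyl}-2-methoxycyclohex-2-en-1-ol (new hydroxyl cis to the side-chain arm and to the silyloxy group) | CC(C)(C)[Si](C)(C)OCC[C@@H]1[C@H](O)C(OC)=C[C@H](O[Si](C)(C)C(C)(C)C)C1
F6 | step 3 | acetate of F5 (bis-silyl ether of 8) | CC(C)(C)[Si](C)(C)OCC[C@@H]1[C@H](OC(C)=O)C(OC)=C[C@H](O[Si](C)(C)C(C)(C)C)C1
F7 | step 4 | (1R,4S,6R)-6-{2-[(tert-butyldimethylsilyl)oxy]ethyl}-4-hydroxy-2-methoxycyclohex-2-en-1-yl acetate (enantiomer of 7) | CC(C)(C)[Si](C)(C)OCC[C@@H]1C[C@H](O)C=C(OC)[C@@H]1OC(C)=O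
F8 | step 4 | isobutyrate of F7 | CC(C)(C)[Si](C)(C)OCC[C@@H]1C[C@H](OC(=O)C(C)C)C=C(OC)[C@@H]1OC(C)=O
F9 | step 8 | (1S,6S)-6-[(2R)-2-hydroxypent-4-en-1-yl]-2-methoxy-4-oxocyclohex-2-en-1-yl acetate | C=CC[C@H](C[C@H]1CC(=O)C=C(OC)[C@H]1OC(C)=O)O
F10 | step 8 | (1S,6S)-6-[(2R,4E)-2-hydroxypentadec-4-en-1-yl]-2-methoxy-4-oxocyclohex-2-en-1-yl acetate | CCCCCCCCCC/C=C/C[C@H](C[C@H]1CC(=O)C=C(OC)[C@H]1OC(C)=O)O
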